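In a one-step world the target would climb to a plateau and stay there. The gamma run instead reads 62.9% at 1.00 h and 55.1% at 6.00 h; taken as first-order, the fall between its last two readings is 0.0369 /h.

| flask | starting material | first nucleophile | second nucleophile | protic impurity | remark | time |
|---|---|---|---|---|---|---|
| gamma | 20 mM | 1.5 equiv | 4 equiv | 0.40 mM | run made earlier |  |
| beta | 20 mM | 2.1 equiv | 4 equiv | 0.40 mM | run made earlier |  |
| delta | 20 mM | 3.3 equiv | 4 equiv | 0.40 mM | run made earlier |  |
| zeta | 30 mM | 1.5 equiv | 4 equiv | 0.40 mM | run made earlier |  |
| amber | 20 mM | 1.50 equiv (fed, over 6.0 h) | 4.00 equiv | 0.400 mM | all else is in the flask from the start; the feed brings no volume worth counting | 10 h |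
| ochre | 20 mM | 1.50 equiv | 4.00 equiv | 0.400 mM | everything together at the start | 10 h |
| violet | 20 mM | 1.50 equiv | 4.00 equiv (fed, over 6.0 h) | 0.400 mM | all else is in the flask from the start; the feed brings no volume worth counting | 10 h |

| gamma: time / h | gamma: target / % | beta: time / h | beta: target / % | delta: time / h | delta: target / % | zeta: time / h | zeta: target / % |
|---|---|---|---|---|---|---|---|
| 0.500 | 51.4 | 0.833 | 69.5 | 1.50 | 78.8 | 0.500 | 50.7 |
| 1.00 | 62.9 | 2.00 | 71.1 | 3.00 | 74.4 | 1.00 | 64.1 |
| 2.50 | 62.7 | 4.00 | 63.3 | 5.00 | 66.8 | 2.50 | 62.4 |
| 6.00 | 55.1 | 6.00 | 60.7 | 6.00 | 66.3 | 6.00 | 53.6 |

(scatter of a reading: 1 percentage point)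



- which flask leads in amount of target, in percent of the starting material charged ("all alike" within 1.5 percentage points) (amber / ochre / violet / all alike)
- how much target is there at the end, in percent of the starting material charged: amber
- how much target is there at the end, in percent of the starting material charged: ochre
- how much target is there at the end, in percent of the starting material charged: violet

The zeta run, at 30 mM of starting material, reads 64.1% at 1.00 h against 62.9% for gamma at 20 mM, so equivalents appear to set the yield, not concentration. The reckoning here therefore has starting material turning first-order into an intermediate, for which the two nucleophiles compete. With the fall undone, gamma extrapolates back to 68.8% and its early reading gives a birth rate of 2.87 /h. Delta, with 3.3 equiv of first nucleophile, extrapolates back to 83.3%, which gives a selectivity factor of 6.04.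

Multiplied by first nucleophile over second nucleophile as the intermediate is born, this factor becomes the capture ratio, and the target's share is ratio/(1 + ratio). At the ochre charges the ratio is 2.27, a share of 69.4% against the 68.8% read from gamma. Beta gives 76.0% against 76.5% read.

A feed of 6.0 h outlasts the starting material's lifetime, read as 0.348 h, by a factor of 17.2, which this reckoning takes to divide the ratio for amber and multiply it for violet. As a power of ten, the capture ratio stands at −0.880 for amber, 0.356 for ochre and 1.59 for violet. One number is not enough, though: the split needs the fade to 69.1% at 10 h. This reckoning then gives 8.06% for amber, 48.0% for ochre and 67.4% for violet.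

The forecast names violet, with 7.3% for amber, 47.5% for ochre and 66% for violet, where “little second nucleophile is present early”.

The flasks give 8.12% for amber, 44.9% for ochre and 61.5% for violet, so violet leads. Other capture product ends at 87.5% in amber, 29.8% in ochre and 4.00% in violet, while one over one plus the capture ratio gives 88.3%, 30.6% and 2.50%.

    second nucleophile + intermediate → other capture product (k = 100 /M/h)
    first nucleophile + intermediate → target (k = 830 /M/h)
    starting material → intermediate (k = 2.90 /h)
    target ⇌ isomer of the product (K = 2.20, k = 0.0530 /h)
    first nucleophile + protic impurity → quenched reagent (k = 6400 /M/h)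

Violet read at 15 h keeps its capture ratio, so share times fade gives 56.1%. The computed flask holds 51.4%.

Readings and results are calculated with constants of no real substance; the scatter is artificial.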